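(Readings and results are simulated for substances that don't exist; the scatter is artificial.)

Equivalents on this bench count against the left-handed substrate, not the racemate, so the reagent can turn over at most the equivalents divided by two as a fraction of the combined charge. The beta run, fed 0.55 equiv, reads 25.8% product at 6.00 min, under its bound of 27.5%, while the delta run, fed 1.1 equiv, reads 30.1%.

| flask | left-handed substrate | right-handed substrate | reagent | precatalyst | remark | time |
|---|---|---|---|---|---|---|
| delta | 0.10 mM | 0.10 mM | 1.1 equiv (fed, over 8.0 s) | 2 mol% | run made earlier; the fed solution adds 0.25 times the starting volume |  |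
| epsilon | 0.15 mM | 0.15 mM | 1.1 equiv (fed, over 8.0 s) | 2 mol% | run made earlier; the fed solution adds 0.25 times the starting volume |  |
| beta | 0.20 mM | 0.20 mM | 0.55 equiv (fed, over 8.0 s) | 2 mol% | run made earlier; the fed solution adds 0.25 times the starting volume |  |
| flask | 0.20 mM | 0.20 mM | 1.10 equiv (fed, over 8.0 s) | 2 mol% | the fed solution adds 0.25 times the starting volume | 6.0 min |

| run | time / min | left-handed product / % | right-handed product / % | left-handed substrate / % |
|---|---|---|---|---|
| delta | 1.50 | 4.1 | 3.4 | 44.5 |
| delta | 3.00 | 8.4 | 8.6 | 40.3 |
| delta | 5.00 | 11.0 | 11.6 | 35.2 |
| delta | 6.00 | 15.4 | 14.7 | 32.7 |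
| epsilon | 0.833 | 3.8 | 2.7 | 44.0 |
| epsilon | 2.00 | 6.9 | 9.9 | 35.4 |
| epsilon | 4.00 | 17.5 | 16.1 | 29.1 |
| epsilon | 6.00 | 19.5 | 21.3 | 23.8 |
| beta | 1.50 | 5.8 | 5.0 | 42.8 |
| beta | 3.00 | 11.0 | 9.1 | 37.1 |
| beta | 5.00 | 11.5 | 12.4 | 32.8 |
| beta | 6.00 | 12.7 | 13.1 | 31.1 |

(standard deviation of a reading: 1 percentage point)

- catalyst is single-handed; left-handed substrate and right-handed substrate are mirror images of each other, charged as a racemate, each of them at the stated concentration
- charges are per starting volume, the dose included; the dosed solution carries all of it
- what may be going on: reagent + catalyst + left-handed substrate -> catalyst + left-handed product; reagent + catalyst + right-handed substrate -> catalyst + right-handed product; left-handed product <-> right-handed product; precatalyst -> catalyst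
- an excess is the difference of the two amounts in percent of their sum
- an excess is below zero if the other one leads

1. excess of left-handed product over right-handed product in the product at 40 s
2. excess of left-handed product over right-handed product in the product at 6.0 min
3. part of the left-handed substrate and right-handed substrate charged together that has reacted at 6.0 min

You take over the flask with the racemate, the precatalyst and the reagent feed. Leave the feed as set, since its 8.0 s is short against 6.0 min. For this flask the reagent ceiling, equivalents divided by two, the most of the combined charge the limiting reagent can convert, is 55.0%.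

Reckon only the gap under it. In the delta run, the part reacted over the part still short of its ceiling reads 1.21 at 6.00 min. Catalyst, reagent and substrate meet in one step, so I scale that ratio by the concentration squared, to 4.84 for this flask. That leaves a gap of 9.4 percentage points, so I expect 45.6% reacted at 6.0 min.

The forecast gives 48% reacted (43% to 52%), higher than my figure, and reasons “so the flask has a ceiling of 55%”. For the product excess it gives 13% (5% to 23%) at 40 s and 0.5% (−1.5% to 4%) at 6.0 min.

The flask gives a product excess of 10.2% at 40 s and 0.0769% at 6.0 min, and 48.5% reacted at 6.0 min, each inside the forecast's range.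

    reagent + catalyst + left-handed substrate → catalyst + left-handed product (k = 1.59 × 10⁷ M⁻² s⁻¹)
    reagent + catalyst + right-handed substrate → catalyst + right-handed product (k = 6.83 × 10⁶ M⁻² s⁻¹)
    left-handed product ⇌ right-handed product (k = 0.0690 s⁻¹)
    precatalyst → catalyst (k = 0.0181 s⁻¹)

This flask ends 6.5 points under its ceiling, against my gap of 9.4 points, and at 6.00 min it holds 12% of its reagent charge. In this flask the half-life of left-handed product by its forward step to right-handed product alone, 0.17 min, is short against 6.0 min, and the product excess stands at 0.0769% by then. The neighbour with 5 mol% of precatalyst has the same reagent charge, so its ceiling stays 55.0%. It reaches 54.3% reacted, with 1.3% of its reagent left.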